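**Plan**

- Labels: the cyclohexene runs C1 (quaternary) to C6 (the CH bearing C8 of coumarin B); Ca=Cb is the Z alkene, Ca on C1 and Cb on C8 of coumarin A. The C1-methyl carbon, Ca, Cb, C8, C7 and the 7-oxygen of coumarin A outline a seven-membered ring whose only alkene has to be cis; this makes a temporary O7–CH2–C(=O)–O–Cb tether possible.
- Retrosynthesis: the C1 methyl is traced back to C1–CH(O7)–CO2H (cutting the bond to the carboxyl carbon and the C–O7 bond, and the O7–CH3 ether). Then the C1–(methyl carbon) bond is cut with Cb–O restored ([3,3]), then the lactone acyl–O bond, the Cb–Ca bond, the ring bonds C1–C6 and C2–C3 (Diels–Alder) and the diene C=C bonds.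
- Forward: 8-formyl-5,7-dimethoxycoumarin feeds both halves. Half B closes the cyclohexene first (dienylcoumarin plus acrolein) and becomes an enol triflate. Ni/Cr coupling joins it to the aryloxyacetate aldehyde of half A, and lactonisation closes the seven-membered lactone. The Ireland–Claisen shift turns that lactone into the spiro seven-membered benzoxepine, and the tether is then cut out (SmI2, O-methylation, hydrodecarboxylation).
- Stereochemistry: C6 comes from the amine-catalysed Diels–Alder reaction, Cb from the ligand-controlled Ni/Cr coupling, and the E exocyclic alkene from the enolate triflation. C1 is set by chirality transfer from Cb through a boat transition state, anti to the C6 aryl; the Z alkene is enforced by the ring that forms.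

Key step: step 11

Assumption: the facial sense of the two reagent-controlled steps (6 and 8) is taken from the usual models for the imidazolidinone iminium ion and the chromium sulfonamide complex; if analysis of 11 or 13 shows the opposite sense, the mirror-image catalyst or ligand is used.

**Route**

Step 1
Reactants: 1 5,7-dimethoxycoumarin
Product: 3 5,7-dimethoxy-2-oxo-2H-chromene-8-carbaldehyde, via aryl iminium chloride 2 (not isolated)
Conditions: POCl3, DMF, 0 → 60 °C; then ice-water
Reagents that add atoms: N,N-dimethylformamide, CN(C)C=O (formyl carbon; its nitrogen stays only in 2); phosphoryl chloride, O=P(Cl)(Cl)Cl (chloride counter-ion of 2 only); water, O (carbonyl oxygen)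
Why: Vilsmeier–Haack formylation of the doubly activated ring should go to C8, which is para to the 5-methoxy group and flanked by only one methoxy group, as in other electrophilic substitutions of 5,7-dioxygenated coumarins, and any 6-formyl isomer is removed by crystallisation.

Step 2
Reactants: 3 5,7-dimethoxy-2-oxo-2H-chromene-8-carbaldehyde
Product: 4 7-hydroxy-5-methoxy-2-oxo-2H-chromene-8-carbaldehyde
Conditions: BCl3, CH2Cl2, −78 → 0 °C; then H2O
Reagents that add atoms: none
Why: Chelation-directed ether cleavage, in which BCl3 bound to the formyl oxygen removes only the ortho (C7) methyl group while the 5-methoxy group para to the aldehyde should stay.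

Step 3
Reactants: 4 7-hydroxy-5-methoxy-2-oxo-2H-chromene-8-carbaldehyde; 5 methyl bromoacetate
Product: 6 methyl 2-[(8-formyl-5-methoxy-2-oxo-2H-chromen-7-yl)oxy]acetate
Conditions: K2CO3, acetone, rt
Reagents that add atoms: none
Why: Williamson O-alkylation of the acidic phenol, kept at room temperature so that the new aryloxyacetate does not condense onto the neighbouring aldehyde.

Step 4
Reactants: 3 5,7-dimethoxy-2-oxo-2H-chromene-8-carbaldehyde; 7 (acetylmethylidene)triphenylphosphorane
Product: 8 5,7-dimethoxy-8-[(1E)-3-oxobut-1-en-1-yl]-2H-chromen-2-one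
Conditions: toluene, 90 °C
Reagents that add atoms: none
Why: Wittig olefination with a stabilised ylide should give the E enone under neutral conditions that leave the lactone alone.

Step 5
Reactants: 8 5,7-dimethoxy-8-[(1E)-3-oxobut-1-en-1-yl]-2H-chromen-2-one
Product: 9 5,7-dimethoxy-8-[(1E)-3-methylbuta-1,3-dien-1-yl]-2H-chromen-2-one
Conditions: Ph3PCH3Br, KOtBu, THF, −78 → 0 °C
Reagents that add atoms: methyltriphenylphosphonium bromide, C[P+](c1ccccc1)(c1ccccc1)c1ccccc1.[Br-]
Why: Wittig methylenation, in which the non-stabilised ylide should add to the ketone far faster than to the conjugated aryl lactone at low temperature, leaving the E styrene geometry untouched.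

Step 6
Reactants: 9 5,7-dimethoxy-8-[(1E)-3-methylbuta-1,3-dien-1-yl]-2H-chromen-2-one; 10 acrolein
Product: 11 (1S,6R)-6-(5,7-dimethoxy-2-oxo-2H-chromen-8-yl)-4-methylcyclohex-3-ene-1-carbaldehyde (cis)
Conditions: (5R)-5-benzyl-2,2,3-trimethylimidazolidin-4-one hydrochloride (20 mol %), MeCN/H2O 95:5, 0 °C → rt
Reagents that add atoms: none
Why: Iminium-catalysed Diels–Alder reaction in which the aryl and methyl groups of the diene both direct the formyl-bearing carbon next to the aryl-bearing one, the endo approach gives the cis adduct, and the benzyl group of the catalyst blocks one face of the acrolein iminium ion so that C6 is set as R (C1 as S); the minor exo (trans) adduct, which carries the opposite C6 configuration, is removed here.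

Step 7
Reactants: 11 (1S,6R)-6-(5,7-dimethoxy-2-oxo-2H-chromen-8-yl)-4-methylcyclohex-3-ene-1-carbaldehyde
Product: 12 (E)-[(2R)-2-(5,7-dimethoxy-2-oxo-2H-chromen-8-yl)-4-methylcyclohex-3-en-1-ylidene]methyl trifluoromethanesulfonate
Conditions: KN(SiMe3)2, THF, −78 °C; then PhNTf2, −78 → 0 °C
Reagents that add atoms: N-phenylbis(trifluoromethanesulfonimide), O=S(=O)(N(c1ccccc1)S(=O)(=O)C(F)(F)F)C(F)(F)F
Why: Enolate O-sulfonylation of an α-branched aldehyde, in which the enolate oxygen should sit on the CH2 side away from the aryl-bearing C6 and so give mainly the E triflate (the Z isomer is separated), the C1 centre being erased on purpose while the non-acidic C6 centre is kept.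

Step 8
Reactants: 12 (E)-[(2R)-2-(5,7-dimethoxy-2-oxo-2H-chromen-8-yl)-4-methylcyclohex-3-en-1-ylidene]methyl trifluoromethanesulfonate; 6 methyl 2-[(8-formyl-5-methoxy-2-oxo-2H-chromen-7-yl)oxy]acetate
Product: 13 methyl 2-({8-[(1S,2E)-2-[(2R)-2-(5,7-dimethoxy-2-oxo-2H-chromen-8-yl)-4-methylcyclohex-3-en-1-ylidene]-1-hydroxyethyl]-5-methoxy-2-oxo-2H-chromen-7-yl}oxy)acetate
Conditions: CrCl2 (4 equiv), N-{2-[(4S)-4-isopropyl-4,5-dihydro-1,3-oxazol-2-yl]-6-methylphenyl}methanesulfonamide (4.4 equiv), Et3N, NiCl2 (5 mol %), THF, rt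
Reagents that add atoms: none
Why: Nozaki–Hiyama–Kishi coupling, in which zerovalent nickel inserts into the alkenyl triflate with retention of geometry, the alkenyl group passes to chromium to give a trivalent alkenylchromium species that tolerates esters and lactones, and the chiral sulfonamide ligand on chromium selects the aldehyde face to set Cb as S; the minor Cb epimer is a diastereomer and is removed here or after step 10.

Step 9
Reactants: 13 methyl 2-({8-[(1S,2E)-2-[(2R)-2-(5,7-dimethoxy-2-oxo-2H-chromen-8-yl)-4-methylcyclohex-3-en-1-ylidene]-1-hydroxyethyl]-5-methoxy-2-oxo-2H-chromen-7-yl}oxy)acetate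
Product: 14 2-({8-[(1S,2E)-2-[(2R)-2-(5,7-dimethoxy-2-oxo-2H-chromen-8-yl)-4-methylcyclohex-3-en-1-ylidene]-1-hydroxyethyl]-5-methoxy-2-oxo-2H-chromen-7-yl}oxy)acetic acid
Conditions: Me3SnOH, 1,2-dichloroethane, 60 °C; then brief cold 0.05 M aq. HCl wash
Reagents that add atoms: trimethyltin hydroxide, C[Sn](C)(C)O (hydroxyl oxygen of the acid)
Why: Tin hydroxide-mediated ester hydrolysis should cleave the activated aryloxyacetate methyl ester under near-neutral conditions that spare both coumarin lactones and the ionisation-prone allylic benzylic alcohol.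

Step 10
Reactants: 14 2-({8-[(1S,2E)-2-[(2R)-2-(5,7-dimethoxy-2-oxo-2H-chromen-8-yl)-4-methylcyclohex-3-en-1-ylidene]-1-hydroxyethyl]-5-methoxy-2-oxo-2H-chromen-7-yl}oxy)acetic acid
Product: 15 seven-membered aryloxyacetate lactone of 14 (4,1-benzodioxepin-3-one ring fused at C7–C8 of coumarin A; Cb S; exocyclic alkene E; C6 R)
Conditions: 2-methyl-6-nitrobenzoic anhydride, 4-(dimethylamino)pyridine, Et3N, CH2Cl2 (2 mM, slow addition), rt
Reagents that add atoms: none
Why: Mixed-anhydride (Shiina) lactonisation, in which the ortho arrangement of the two arms on coumarin A holds acid and alcohol close so that the seven-membered ring should close in preference to dimerisation, with retention at Cb because only the acyl carbon is attacked.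

Step 11
Reactants: 15 seven-membered aryloxyacetate lactone (Cb S; exocyclic alkene E; C6 R)
Product: 18 spiro benzoxepine carboxylic acid (2,3-dihydro-1-benzoxepine fused to coumarin A and spiro at C1 of the cyclohexene; carboxyl-bearing carbon S; spiro carbon S; C6 R; Ca=Cb cis), via silyl ketene acetal 16 (not isolated), via trimethylsilyl ester 17 (not isolated)
Conditions: LiN(SiMe3)2, TMSCl, Et3N, THF, −78 °C → rt; then toluene, 80 °C; then aq. citric acid
Reagents that add atoms: chlorotrimethylsilane, C[Si](C)(C)Cl (silyl group of 16 and 17 only)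
Why: Proposed new method: deprotonation of the aryloxyacetate lactone with in situ silylation gives the ring-locked silyl ketene acetal 16, whose ketene acetal carbon bonds to C1 of the cyclohexylidene while the Cb–O bond breaks in a suprafacial [3,3] shift; the closest known reaction type is the Ireland–Claisen ring contraction of alkenyl-substituted lactones, which has not been run on a benzo-fused aryloxyacetate lactone or onto a fully substituted alkene terminus. The new seven-membered 2,3-dihydro-1-benzoxepine ring is closed by that C–C bond in a 7-endo sense (Ca and C1 both end inside it), spiro to the cyclohexene, through a boat-shaped six-atom array, because the three-atom bridge O7–C7–C8 links the ketene acetal carbon to Cb and cannot span a chair. The same bridge forces Ca=Cb to be cis inside the new ring, which is the Z styrene of the target. The quaternary centre C1 is set by chirality transfer from (S)-Cb through this boat with the E alkene, which delivers the new bond to the face anti to the C6 aryl (matched case), so the carbon that becomes the methyl group ends trans to coumarin B. The carboxyl-bearing centre follows from the ring-enforced ketene acetal geometry and the boat, and is erased later. The step needs the [3,3] shift to outrun ionisation of the doubly activated Cb–O ester, which basic enolisation without a Lewis acid should secure.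

Step 12
Reactants: 18 spiro benzoxepine carboxylic acid
Product: 19 methyl ester of 18 (same configurations)
Conditions: TMSCHN2, toluene/MeOH, 0 °C
Reagents that add atoms: (trimethylsilyl)diazomethane, C[Si](C)(C)C=[N+]=[N-]
Why: Diazoalkane esterification under neutral conditions should turn the carboxyl group into an electron acceptor for the next step without touching the lactones.

Step 13
Reactants: 19 methyl ester of the spiro benzoxepine acid
Product: 20 methyl 2-[(1S,6R)-6-(5,7-dimethoxy-2-oxo-2H-chromen-8-yl)-1-[(Z)-2-(7-hydroxy-5-methoxy-2-oxo-2H-chromen-8-yl)ethenyl]-4-methylcyclohex-3-en-1-yl]acetate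
Conditions: SmI2 (2.5 equiv), THF/MeOH, −78 °C
Reagents that add atoms: none
Why: Reductive cleavage of an α-heteroatom-substituted ester by divalent samarium, in which electron transfer expels the coumarin-7-oxide (a good leaving group) and methanol protonates the samarium enolate to leave CH2CO2Me on C1 and the free 7-phenol, while low temperature, the absence of HMPA and only a small excess of reagent should keep the coumarin double bonds from being reduced.

Step 14
Reactants: 20 methyl 2-[(1S,6R)-6-(5,7-dimethoxy-2-oxo-2H-chromen-8-yl)-1-[(Z)-2-(7-hydroxy-5-methoxy-2-oxo-2H-chromen-8-yl)ethenyl]-4-methylcyclohex-3-en-1-yl]acetate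
Product: 21 methyl 2-[(1S,6R)-6-(5,7-dimethoxy-2-oxo-2H-chromen-8-yl)-1-[(Z)-2-(5,7-dimethoxy-2-oxo-2H-chromen-8-yl)ethenyl]-4-methylcyclohex-3-en-1-yl]acetate
Conditions: MeI, K2CO3, acetone, rt
Reagents that add atoms: iodomethane, CI
Why: Williamson O-methylation of the phenoxide should restore the 7-methoxy group of coumarin A, its oxygen being the former tether atom.

Step 15
Reactants: 21 methyl 2-[(1S,6R)-6-(5,7-dimethoxy-2-oxo-2H-chromen-8-yl)-1-[(Z)-2-(5,7-dimethoxy-2-oxo-2H-chromen-8-yl)ethenyl]-4-methylcyclohex-3-en-1-yl]acetate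
Product: 22 2-[(1S,6R)-6-(5,7-dimethoxy-2-oxo-2H-chromen-8-yl)-1-[(Z)-2-(5,7-dimethoxy-2-oxo-2H-chromen-8-yl)ethenyl]-4-methylcyclohex-3-en-1-yl]acetic acid
Conditions: Me3SnOH, 1,2-dichloroethane, 80 °C; then 1 M aq. HCl
Reagents that add atoms: trimethyltin hydroxide, C[Sn](C)(C)O (hydroxyl oxygen of the acid)
Why: Tin hydroxide-mediated hydrolysis should cleave the methyl ester without lasting opening of the coumarins, which reclose on the acidic work-up if touched.

Step 16
Reactants: 22 2-[(1S,6R)-6-(5,7-dimethoxy-2-oxo-2H-chromen-8-yl)-1-[(Z)-2-(5,7-dimethoxy-2-oxo-2H-chromen-8-yl)ethenyl]-4-methylcyclohex-3-en-1-yl]acetic acid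
Product: 24 8-[(Z)-2-[(1R,6R)-6-(5,7-dimethoxy-2-oxo-2H-chromen-8-yl)-1,4-dimethylcyclohex-3-en-1-yl]ethenyl]-5,7-dimethoxy-2H-chromen-2-one (target), via thiohydroxamate ester 23 (not isolated)
Conditions: 1-hydroxypyridine-2(1H)-thione, N,N'-dicyclohexylcarbodiimide, 4-(dimethylamino)pyridine (cat.), CH2Cl2, 0 °C, dark; then PhSeH (10 equiv, about 1 M), benzene, tungsten lamp, 5 °C
Reagents that add atoms: 1-hydroxypyridine-2(1H)-thione, ON1C=CC=CC1=S (part of 23 only)
Why: Barton reductive decarboxylation, in which visible light fragments the thiohydroxamate ester to CO2 and the primary radical on the C1 methylene, and the high concentration of PhSeH (the fastest hydrogen donor available) should trap that radical before it can attack Ca=Cb and undergo a 1,2-vinyl shift, C1 and the Z alkene not being involved.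

**Compound list**

1 | 5,7-dimethoxycoumarin | COc1cc(OC)c2ccc(=O)oc2c1 | starting material
2 | N-[(5,7-dimethoxy-2-oxo-2H-chromen-8-yl)methylidene]-N-methylmethanaminium chloride (not isolated) | COc1cc(OC)c2ccc(=O)oc2c1C=[N+](C)C.[Cl-] | intermediate
3 | 5,7-dimethoxy-2-oxo-2H-chromene-8-carbaldehyde | COc1cc(OC)c2ccc(=O)oc2c1C=O | intermediate
4 | 7-hydroxy-5-methoxy-2-oxo-2H-chromene-8-carbaldehyde | COc1cc(O)c(C=O)c2oc(=O)ccc12 | intermediate
5 | methyl bromoacetate | COC(=O)CBr | starting material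
6 | methyl 2-[(8-formyl-5-methoxy-2-oxo-2H-chromen-7-yl)oxy]acetate | COC(=O)COc1cc(OC)c2ccc(=O)oc2c1C=O | intermediate
7 | (acetylmethylidene)triphenylphosphorane | CC(=O)C=P(c1ccccc1)(c1ccccc1)c1ccccc1 | starting material
8 | 5,7-dimethoxy-8-[(1E)-3-oxobut-1-en-1-yl]-2H-chromen-2-one | COc1cc(OC)c2ccc(=O)oc2c1/C=C/C(C)=O | intermediate
9 | 5,7-dimethoxy-8-[(1E)-3-methylbuta-1,3-dien-1-yl]-2H-chromen-2-one | COc1cc(OC)c2ccc(=O)oc2c1/C=C/C(C)=C | intermediate
10 | acrolein | C=CC=O | starting material
11 | (1S,6R)-6-(5,7-dimethoxy-2-oxo-2H-chromen-8-yl)-4-methylcyclohex-3-ene-1-carbaldehyde (cis) | O=C[C@H]1CCC(C)=C[C@H]1c2c(OC)cc(OC)c3ccc(=O)oc23 | intermediate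
12 | (E)-[(2R)-2-(5,7-dimethoxy-2-oxo-2H-chromen-8-yl)-4-methylcyclohex-3-en-1-ylidene]methyl trifluoromethanesulfonate | O=S(=O)(O/C=C1\CCC(C)=C[C@H]1c2c(OC)cc(OC)c3ccc(=O)oc23)C(F)(F)F | intermediate
13 | methyl 2-({8-[(1S,2E)-2-[(2R)-2-(5,7-dimethoxy-2-oxo-2H-chromen-8-yl)-4-methylcyclohex-3-en-1-ylidene]-1-hydroxyethyl]-5-methoxy-2-oxo-2H-chromen-7-yl}oxy)acetate | COC(=O)COc1cc(OC)c2ccc(=O)oc2c1[C@@H](O)/C=C3\CCC(C)=C[C@H]3c4c(OC)cc(OC)c5ccc(=O)oc45 | intermediate
14 | 2-({8-[(1S,2E)-2-[(2R)-2-(5,7-dimethoxy-2-oxo-2H-chromen-8-yl)-4-methylcyclohex-3-en-1-ylidene]-1-hydroxyethyl]-5-methoxy-2-oxo-2H-chromen-7-yl}oxy)acetic acid | OC(=O)COc1cc(OC)c2ccc(=O)oc2c1[C@@H](O)/C=C3\CCC(C)=C[C@H]3c4c(OC)cc(OC)c5ccc(=O)oc45 | intermediate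
15 | seven-membered aryloxyacetate lactone of 14 (4,1-benzodioxepin-3-one fused at C7–C8 of coumarin A; Cb S, exocyclic alkene E, C6 R) | O=C1COc2cc(OC)c3ccc(=O)oc3c2[C@H](/C=C4\CCC(C)=C[C@H]4c5c(OC)cc(OC)c6ccc(=O)oc56)O1 | intermediate
16 | trimethylsilyl ketene acetal of lactone 15 (not isolated) | C[Si](C)(C)OC1=COc2cc(OC)c3ccc(=O)oc3c2[C@H](/C=C4\CCC(C)=C[C@H]4c5c(OC)cc(OC)c6ccc(=O)oc56)O1 | intermediate
17 | trimethylsilyl ester of acid 18 (not isolated) | COc1cc2c(c3oc(=O)ccc13)/C=C\[C@@]4([C@H](O2)C(=O)O[Si](C)(C)C)CCC(C)=C[C@H]4c5c(OC)cc(OC)c6ccc(=O)oc56 | intermediate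
18 | spiro benzoxepine carboxylic acid (carboxyl-bearing carbon S, spiro carbon S, C6 R, Ca=Cb cis) | COc1cc2c(c3oc(=O)ccc13)/C=C\[C@@]4([C@H](O2)C(=O)O)CCC(C)=C[C@H]4c5c(OC)cc(OC)c6ccc(=O)oc56 | intermediate
19 | methyl ester of 18 | COc1cc2c(c3oc(=O)ccc13)/C=C\[C@@]4([C@H](O2)C(=O)OC)CCC(C)=C[C@H]4c5c(OC)cc(OC)c6ccc(=O)oc56 | intermediate
20 | methyl 2-[(1S,6R)-6-(5,7-dimethoxy-2-oxo-2H-chromen-8-yl)-1-[(Z)-2-(7-hydroxy-5-methoxy-2-oxo-2H-chromen-8-yl)ethenyl]-4-methylcyclohex-3-en-1-yl]acetate | COc1cc(O)c(c2oc(=O)ccc12)/C=C\[C@@]3(CC(=O)OC)CCC(C)=C[C@H]3c4c(OC)cc(OC)c5ccc(=O)oc45 | intermediate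
21 | methyl 2-[(1S,6R)-6-(5,7-dimethoxy-2-oxo-2H-chromen-8-yl)-1-[(Z)-2-(5,7-dimethoxy-2-oxo-2H-chromen-8-yl)ethenyl]-4-methylcyclohex-3-en-1-yl]acetate | COc1cc(OC)c(c2oc(=O)ccc12)/C=C\[C@@]3(CC(=O)OC)CCC(C)=C[C@H]3c4c(OC)cc(OC)c5ccc(=O)oc45 | intermediate
22 | 2-[(1S,6R)-6-(5,7-dimethoxy-2-oxo-2H-chromen-8-yl)-1-[(Z)-2-(5,7-dimethoxy-2-oxo-2H-chromen-8-yl)ethenyl]-4-methylcyclohex-3-en-1-yl]acetic acid | COc1cc(OC)c(c2oc(=O)ccc12)/C=C\[C@@]3(CC(=O)O)CCC(C)=C[C@H]3c4c(OC)cc(OC)c5ccc(=O)oc45 | intermediate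
23 | 2-thioxopyridin-1(2H)-yl ester of acid 22 (not isolated) | COc1cc(OC)c(c2oc(=O)ccc12)/C=C\[C@@]3(CC(=O)ON6C=CC=CC6=S)CCC(C)=C[C@H]3c4c(OC)cc(OC)c5ccc(=O)oc45 | intermediate
24 | 8-[(Z)-2-[(1R,6R)-6-(5,7-dimethoxy-2-oxo-2H-chromen-8-yl)-1,4-dimethylcyclohex-3-en-1-yl]ethenyl]-5,7-dimethoxy-2H-chromen-2-one | COc1cc(OC)c2ccc(=O)oc2c1/C=C\[C@@]1(C)CCC(C)=C[C@H]1c1c(OC)cc(OC)c2ccc(=O)oc12 | target

**Step count and risks**

Total: 16 steps. Longest linear sequence: 14 steps (steps 1 and 4 to 16, from 5,7-dimethoxycoumarin).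

Steps most likely to fail:

1. Step 11 (Proposed new method). The boat-shaped shift has to bring the ring CH2 next to C1, the bridge oxygen and C8 close together, so it may be slower than ionisation of the doubly activated Cb–O bond. That would scramble Cb, give [1,3]-shifted or eliminated material, and lose facial fidelity at C1. The fallback uses known chemistry, sets out from 11 and returns at 24. The potassium enolate of 11 (KN(SiMe3)2, THF, −78 °C) is methylated with MeI anti to the neighbouring aryl group to give the quaternary aldehyde (1S,6S)-6-(5,7-dimethoxy-2-oxo-2H-chromen-8-yl)-1,4-dimethylcyclohex-3-ene-1-carbaldehyde F1. Dimethyl (1-diazo-2-oxopropyl)phosphonate with K2CO3 in MeOH converts it into the terminal alkyne F2. Sonogashira coupling (Pd(PPh3)2Cl2, CuI, Et3N) with 8-iodo-5,7-dimethoxycoumarin F3, made from 1 with N-iodosuccinimide and CF3CO2H, gives the aryl alkyne F4. Semihydrogenation (H2, Pd/CaCO3 poisoned with Pb(OAc)2, quinoline) then gives 24 with the Z alkene.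

2. Step 13. Electron transfer may go to the coumarin rings instead of the ester, which would reduce the C3=C4 bonds or cause reductive dimerisation. The fallback avoids single-electron reduction of the ester; it sets out from 18 and returns at 24. Oxidative decarboxylation of the α-aryloxy acid with Pb(OAc)4 (benzene/pyridine, rt) gives the cyclic O-aryl O-acetyl acetal F5. K2CO3 in MeOH removes the acetate and the hemiacetal opens to the phenol aldehyde F6, which is O-methylated (MeI, K2CO3) to the dimethoxy aldehyde F7. NaBH4 (MeOH/THF, 0 °C) gives the neopentyl alcohol F8, and PhOC(S)Cl with pyridine gives the O-phenyl thionocarbonate F9. Barton–McCombie deoxygenation (Bu3SnH, PhSeSePh cat., AIBN, benzene, 80 °C) then gives 24; it passes through the same primary radical as step 16, so the selenol additive is kept.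

3. Step 16. The primary radical may add 3-exo to Ca=Cb and reopen (1,2-vinyl shift), or reversible addition of the selenium-centred radical may isomerise the Z alkene. The fallback avoids a free radical; it sets out from 22 and returns at 24. EtSH with N,N'-dicyclohexylcarbodiimide and 4-(dimethylamino)pyridine gives the S-ethyl thioester F10. Fukuyama reduction (Et3SiH, Pd/C, acetone, rt) gives the aldehyde F11. Tsuji–Wilkinson decarbonylation (RhCl(PPh3)3, 1 equiv, toluene, 110 °C) then gives 24: the alkylrhodium intermediate has no β-hydrogen because C1 is quaternary, and the hindered Ca=Cb should not enter hydroacylation.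

Further compounds

F1 | step 11 | (1S,6S)-6-(5,7-dimethoxy-2-oxo-2H-chromen-8-yl)-1,4-dimethylcyclohex-3-ene-1-carbaldehyde | O=C[C@@]1(C)CCC(C)=C[C@H]1c2c(OC)cc(OC)c3ccc(=O)oc23
F2 | step 11 | 8-[(1R,6S)-6-ethynyl-3,6-dimethylcyclohex-2-en-1-yl]-5,7-dimethoxy-2H-chromen-2-one | C#C[C@@]1(C)CCC(C)=C[C@H]1c2c(OC)cc(OC)c3ccc(=O)oc23
F3 | step 11 | 8-iodo-5,7-dimethoxy-2H-chromen-2-one | COc1cc(OC)c2ccc(=O)oc2c1I
F4 | step 11 | 8-{[(1S,6R)-6-(5,7-dimethoxy-2-oxo-2H-chromen-8-yl)-1,4-dimethylcyclohex-3-en-1-yl]ethynyl}-5,7-dimethoxy-2H-chromen-2-one | COc1cc(OC)c2ccc(=O)oc2c1C#C[C@@]3(C)CCC(C)=C[C@H]3c4c(OC)cc(OC)c5ccc(=O)oc45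
F5 | step 13 | spiro 2-acetoxy-2,3-dihydro-1-benzoxepine acetal from 18 (acetal carbon as a mixture of epimers; spiro carbon and C6 as in 18) | COc1cc2c(c3oc(=O)ccc13)/C=C\[C@@]4(C(O2)OC(C)=O)CCC(C)=C[C@H]4c5c(OC)cc(OC)c6ccc(=O)oc56
F6 | step 13 | (1S,6S)-6-(5,7-dimethoxy-2-oxo-2H-chromen-8-yl)-1-[(Z)-2-(7-hydroxy-5-methoxy-2-oxo-2H-chromen-8-yl)ethenyl]-4-methylcyclohex-3-ene-1-carbaldehyde | COc1cc(O)c(c2oc(=O)ccc12)/C=C\[C@@]3(C=O)CCC(C)=C[C@H]3c4c(OC)cc(OC)c5ccc(=O)oc45
F7 | step 13 | (1S,6S)-6-(5,7-dimethoxy-2-oxo-2H-chromen-8-yl)-1-[(Z)-2-(5,7-dimethoxy-2-oxo-2H-chromen-8-yl)ethenyl]-4-methylcyclohex-3-ene-1-carbaldehyde | COc1cc(OC)c(c2oc(=O)ccc12)/C=C\[C@@]3(C=O)CCC(C)=C[C@H]3c4c(OC)cc(OC)c5ccc(=O)oc45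
F8 | step 13 | 8-[(Z)-2-[(1S,6R)-6-(5,7-dimethoxy-2-oxo-2H-chromen-8-yl)-1-(hydroxymethyl)-4-methylcyclohex-3-en-1-yl]ethenyl]-5,7-dimethoxy-2H-chromen-2-one | COc1cc(OC)c(c2oc(=O)ccc12)/C=C\[C@@]3(CO)CCC(C)=C[C@H]3c4c(OC)cc(OC)c5ccc(=O)oc45
F9 | step 13 | O-phenyl thionocarbonate of alcohol F8 | COc1cc(OC)c(c2oc(=O)ccc12)/C=C\[C@@]3(COC(=S)Oc6ccccc6)CCC(C)=C[C@H]3c4c(OC)cc(OC)c5ccc(=O)oc45
F10 | step 16 | S-ethyl thioester of acid 22 | COc1cc(OC)c(c2oc(=O)ccc12)/C=C\[C@@]3(CC(=O)SCC)CCC(C)=C[C@H]3c4c(OC)cc(OC)c5ccc(=O)oc45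
F11 | step 16 | 2-[(1S,6R)-6-(5,7-dimethoxy-2-oxo-2H-chromen-8-yl)-1-[(Z)-2-(5,7-dimethoxy-2-oxo-2H-chromen-8-yl)ethenyl]-4-methylcyclohex-3-en-1-yl]acetaldehyde | COc1cc(OC)c(c2oc(=O)ccc12)/C=C\[C@@]3(CC=O)CCC(C)=C[C@H]3c4c(OC)cc(OC)c5ccc(=O)oc45
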